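**Plan**
- Retrosynthesis: the lactone unit O1–C2(=O) is read as CO2 lodged between C3 and the aromatic carbon C8a. Cutting C3–C2 and O1–C8a leaves CO2 and a 2,2-diarylethyl nucleophile whose ring A carries fluorine at C8a.
- Enabling feature: C8a lies ortho to the C8 ketone carbonyl of the 3-phenylpropanoyl group, so a C8a–F bond is an SNAr site. The C5 and C7 oxygens stay as methyl ethers, so only C8a can receive the lactone oxygen, which fixes the 8-acyl (not 6-acyl) constitution.
- Further cuts: C3–I from C3–OH from C3–B; C4–H and C3–B across a 1,1-diarylethene; C4–C4a (Suzuki); C4a–Br; C8–acyl (Friedel–Crafts).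
- Forward order: the benzene ring A is bought and is acylated, brominated and coupled to the α-arylvinyl boronate. The pyranone ring is the only ring made and closes in the key step, followed by O-demethylation.
- Stereochemistry: the (S) centre at C4 comes from ligand-controlled Cu–boryl addition and protonation of the 1,1-diarylethene in step 4; no later step makes or breaks a bond at C4.

Key step: step 6

Assumption: the α-arylvinyl boronate 5 is taken as a catalogue reagent.

**Step 1**
Reactants: 1 1-fluoro-3,5-dimethoxybenzene; 2 3-phenylpropanoic acid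
Product: 3 1-(2-fluoro-4,6-dimethoxyphenyl)-3-phenylpropan-1-one
Conditions: (CF3CO)2O, 85% H3PO4 (cat.), MeCN, 0 °C to 40 °C
Reagents that add atoms: none
Why: Friedel–Crafts acylation through the mixed trifluoroacetic anhydride of 2 should attack the carbon of 1 that is para to one methoxy group and flanked by fluorine, the carbon between the two methoxy groups being the more shielded site.

**Step 2**
Reactants: 3 1-(2-fluoro-4,6-dimethoxyphenyl)-3-phenylpropan-1-one
Product: 4 1-(3-bromo-2-fluoro-4,6-dimethoxyphenyl)-3-phenylpropan-1-one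
Conditions: NBS, MeCN, 0 °C to rt
Reagents that add atoms: N-bromosuccinimide, O=C1CCC(=O)N1Br
Why: Electrophilic aromatic bromination should enter between fluorine and the 4-methoxy group (para to the 6-methoxy group), because the other free position is flanked by two methoxy groups, one of them turned toward it by the neighbouring acyl group.

**Step 3**
Reactants: 4 1-(3-bromo-2-fluoro-4,6-dimethoxyphenyl)-3-phenylpropan-1-one; 5 2-[1-(4-methoxyphenyl)ethenyl]-4,4,5,5-tetramethyl-1,3,2-dioxaborolane
Product: 6 1-{2-fluoro-4,6-dimethoxy-3-[1-(4-methoxyphenyl)ethenyl]phenyl}-3-phenylpropan-1-one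
Conditions: Pd(OAc)2 (3 mol %), SPhos (6 mol %), K3PO4, toluene/H2O, 80 °C
Reagents that add atoms: none
Why: Suzuki–Miyaura coupling with a dialkylbiarylphosphine ligand should tolerate the di-ortho-substituted bromide, while the C–F bond and the ketone are inert to Pd(0) under these conditions.

**Step 4**
Reactants: 6 1-{2-fluoro-4,6-dimethoxy-3-[1-(4-methoxyphenyl)ethenyl]phenyl}-3-phenylpropan-1-one
Product: 8 1-{2-fluoro-3-[(1S)-2-hydroxy-1-(4-methoxyphenyl)ethyl]-4,6-dimethoxyphenyl}-3-phenylpropan-1-one, via pinacol boronate 7 (not isolated)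
Conditions: B2pin2, CuCl (5 mol %), chiral sulfonate-bearing imidazolinium salt (NHC precursor, 5.5 mol %), NaOt-Bu (20 mol %), MeOH (2 equiv), THF, −15 °C; then NaBO3·4H2O, THF/H2O, rt
Reagents that add atoms: bis(pinacolato)diboron, CC1(C)OB(OC1(C)C)B1OC(C)(C)C(C)(C)O1 (boron of 7); sodium perborate, [Na+].[Na+].O[B-]1(O)OO[B-](O)(O)OO1 (oxygen of 8)
Why: Cu-catalysed enantioselective protoboration of a 1,1-disubstituted aryl alkene, followed by stereoretentive C–B oxidation, should place boron on the CH2 terminus and create C4 by stereoretentive protonation of the diarylmethyl–copper with MeOH; the ligand distinguishes the twisted di-ortho-substituted ring from the flat anisyl ring, and the ligand antipode that delivers the (S) centre is used.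

**Step 5**
Reactants: 8 1-{2-fluoro-3-[(1S)-2-hydroxy-1-(4-methoxyphenyl)ethyl]-4,6-dimethoxyphenyl}-3-phenylpropan-1-one
Product: 9 1-{2-fluoro-3-[(1S)-2-iodo-1-(4-methoxyphenyl)ethyl]-4,6-dimethoxyphenyl}-3-phenylpropan-1-one
Conditions: PPh3, I2, imidazole, CH2Cl2, 0 °C to rt
Reagents that add atoms: iodine, II
Why: Appel-type iodination proceeds by SN2 attack of iodide on the primary alkoxyphosphonium carbon and should leave the adjacent C4 centre untouched.

**Step 6**
Reactants: 9 1-{2-fluoro-3-[(1S)-2-iodo-1-(4-methoxyphenyl)ethyl]-4,6-dimethoxyphenyl}-3-phenylpropan-1-one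
Product: 12 (4S)-5,7-dimethoxy-4-(4-methoxyphenyl)-8-(3-phenylpropanoyl)-3,4-dihydro-2H-chromen-2-one, via alkylzinc iodide 10 (not isolated), via zinc carboxylate 11 (not isolated)
Conditions: Zn dust (TMSCl-activated), LiCl, THF, 40 °C; then CO2 (1 atm), DMF, 50 °C; then Cs2CO3, 90 °C
Reagents that add atoms: carbon dioxide, O=C=O; zinc, [Zn] (held only in 10 and 11)
Why: Proposed new method: zinc inserts into the primary C3–I bond, CO2 inserts into the C(sp3)–Zn bond in DMF/LiCl to forge C3–C2, and the carboxylate, freed from zinc by Cs2CO3, adds through O1 to the fluorine-bearing carbon C8a and expels fluoride via a Meisenheimer intermediate whose charge rests on the ortho C8 ketone, forging O1–C8a. The closest known reaction types are the LiCl-promoted carboxylation of alkylzinc halides with CO2 and the intramolecular SNAr O-arylation of oxygen nucleophiles at ortho-acyl aryl fluorides (chromone and xanthone closures), which have not been combined as one carboxylative lactonisation. The pyranone ring closes by a 6-exo-trig addition–elimination at an aromatic carbon. No stereocentre is formed, and C4 takes part in no bond change and is not acidic under carbonate, so the (S) configuration from step 4 should be carried through. The step needs the alkylzinc to choose CO2 over the hindered aryl ketone, which the low carbonyl reactivity of RZnI secures, and it needs closure at C8a and not at the C5 oxygen, which is secured because C8a holds the only leaving group while C5 and C7 are inert methyl ethers.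

**Step 7**
Reactants: 12 (4S)-5,7-dimethoxy-4-(4-methoxyphenyl)-8-(3-phenylpropanoyl)-3,4-dihydro-2H-chromen-2-one
Product: 13 (4S)-5,7-dihydroxy-4-(4-hydroxyphenyl)-8-(3-phenylpropanoyl)-3,4-dihydro-2H-chromen-2-one
Conditions: BBr3 (6 equiv), CH2Cl2, −78 °C to 0 °C; ice-water quench
Reagents that add atoms: none
Why: Lewis-acid cleavage of the three aryl methyl ethers with BBr3 at low temperature should spare the aryl lactone, the ketone and C4, and a cold, brief aqueous quench limits acid-mediated lactone migration to the freed C5 hydroxyl.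

**Compound list**
1 | 1-fluoro-3,5-dimethoxybenzene | COc1cc(F)cc(OC)c1 | starting material
2 | 3-phenylpropanoic acid | OC(=O)CCc1ccccc1 | starting material
3 | 1-(2-fluoro-4,6-dimethoxyphenyl)-3-phenylpropan-1-one | COc1cc(F)c(C(=O)CCc2ccccc2)c(OC)c1 | intermediate
4 | 1-(3-bromo-2-fluoro-4,6-dimethoxyphenyl)-3-phenylpropan-1-one | COc1cc(OC)c(C(=O)CCc2ccccc2)c(F)c1Br | intermediate
5 | 2-[1-(4-methoxyphenyl)ethenyl]-4,4,5,5-tetramethyl-1,3,2-dioxaborolane | C=C(B1OC(C)(C)C(C)(C)O1)c1ccc(OC)cc1 | starting material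
6 | 1-{2-fluoro-4,6-dimethoxy-3-[1-(4-methoxyphenyl)ethenyl]phenyl}-3-phenylpropan-1-one | C=C(c1ccc(OC)cc1)c1c(OC)cc(OC)c(C(=O)CCc2ccccc2)c1F | intermediate
7 | 1-{2-fluoro-4,6-dimethoxy-3-[(1S)-1-(4-methoxyphenyl)-2-(4,4,5,5-tetramethyl-1,3,2-dioxaborolan-2-yl)ethyl]phenyl}-3-phenylpropan-1-one | CC1(C)OB(C[C@@H](c2ccc(OC)cc2)c2c(OC)cc(OC)c(C(=O)CCc3ccccc3)c2F)OC1(C)C | intermediate (not isolated)
8 | 1-{2-fluoro-3-[(1S)-2-hydroxy-1-(4-methoxyphenyl)ethyl]-4,6-dimethoxyphenyl}-3-phenylpropan-1-one | OC[C@@H](c1ccc(OC)cc1)c1c(OC)cc(OC)c(C(=O)CCc2ccccc2)c1F | intermediate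
9 | 1-{2-fluoro-3-[(1S)-2-iodo-1-(4-methoxyphenyl)ethyl]-4,6-dimethoxyphenyl}-3-phenylpropan-1-one | IC[C@@H](c1ccc(OC)cc1)c1c(OC)cc(OC)c(C(=O)CCc2ccccc2)c1F | intermediate
10 | iodo{(2S)-2-[2-fluoro-4,6-dimethoxy-3-(3-phenylpropanoyl)phenyl]-2-(4-methoxyphenyl)ethyl}zinc | I[Zn]C[C@@H](c1ccc(OC)cc1)c1c(OC)cc(OC)c(C(=O)CCc2ccccc2)c1F | intermediate (not isolated)
11 | iodozinc (3S)-3-[2-fluoro-4,6-dimethoxy-3-(3-phenylpropanoyl)phenyl]-3-(4-methoxyphenyl)propanoate | O=C(O[Zn]I)C[C@@H](c1ccc(OC)cc1)c1c(OC)cc(OC)c(C(=O)CCc2ccccc2)c1F | intermediate (not isolated)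
12 | (4S)-5,7-dimethoxy-4-(4-methoxyphenyl)-8-(3-phenylpropanoyl)-3,4-dihydro-2H-chromen-2-one | O=C1C[C@@H](c2ccc(OC)cc2)c2c(OC)cc(OC)c(C(=O)CCc3ccccc3)c2O1 | intermediate
13 | (4S)-5,7-dihydroxy-4-(4-hydroxyphenyl)-8-(3-phenylpropanoyl)-3,4-dihydro-2H-chromen-2-one | O=C1C[C@@H](c2ccc(O)cc2)c2c(O)cc(O)c(C(=O)CCc3ccccc3)c2O1 | target

**Count and risks**
Total steps: 7. Longest linear sequence: 7 (steps 1–7 from compound 1).

Steps most likely to fail:

1. Step 6 (the labelled step). The fluoride displacement may stall because the zinc-bound carboxylate is a weak nucleophile, or dimethylamine released from hot DMF may compete at C8a. Fallback, from 9 with known chemistry only: zinc insertion and carboxylation are run as before, but the mixture is quenched with aqueous HCl to isolate (3S)-3-[2-fluoro-4,6-dimethoxy-3-(3-phenylpropanoyl)phenyl]-3-(4-methoxyphenyl)propanoic acid F1. Aqueous KOH in DMSO at 80 °C then exchanges the fluorine for hydroxyl by hydroxide SNAr ortho to the ketone, giving after acidification (3S)-3-[2-hydroxy-4,6-dimethoxy-3-(3-phenylpropanoyl)phenyl]-3-(4-methoxyphenyl)propanoic acid F2. TsOH-catalysed lactonisation in toluene closes the ester bond onto the only free phenol and comes back to the route at 12.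

2. Step 4. The Cu–boryl species may add to the ketone carbonyl instead of the hindered alkene, or facial discrimination between the two aryl groups may be weak. Fallback, from 6: Rh-catalysed hydroboration with catecholborane (RhCl(PPh3)3, THF), where the catalysed alkene addition outruns ketone reduction, gives racemic 1-{3-[2-(1,3,2-benzodioxaborol-2-yl)-1-(4-methoxyphenyl)ethyl]-2-fluoro-4,6-dimethoxyphenyl}-3-phenylpropan-1-one F3, which is not isolated. Perborate oxidation gives racemic 1-{2-fluoro-3-[2-hydroxy-1-(4-methoxyphenyl)ethyl]-4,6-dimethoxyphenyl}-3-phenylpropan-1-one F4. Esterification with (S)-2-methoxy-2-phenylacetic acid (DCC, DMAP) gives (2S)-2-[2-fluoro-4,6-dimethoxy-3-(3-phenylpropanoyl)phenyl]-2-(4-methoxyphenyl)ethyl (2S)-2-methoxy-2-phenylacetate F5 and its diastereomer (2R)-2-[2-fluoro-4,6-dimethoxy-3-(3-phenylpropanoyl)phenyl]-2-(4-methoxyphenyl)ethyl (2S)-2-methoxy-2-phenylacetate F6, to be separated by crystallisation or chromatography. Methanolysis of F5 (K2CO3 cat., MeOH, 0 °C) comes back to the route at 8.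

3. Step 2. Bromine may enter the carbon between the two methoxy groups, or the ketone α-position may be brominated. Fallback, from 1: ortho-lithiation (n-BuLi, THF, −78 °C) at the C–H flanked by fluorine and methoxy gives (2-fluoro-4,6-dimethoxyphenyl)lithium F7. Bromine transfer from BrCF2CF2Br gives 2-bromo-1-fluoro-3,5-dimethoxybenzene F8. Acylation of F8 with 2 under the conditions of step 1, at the remaining fluorine-flanked carbon, comes back to the route at 4.

**Further compounds**
F1 | step 6 | (3S)-3-[2-fluoro-4,6-dimethoxy-3-(3-phenylpropanoyl)phenyl]-3-(4-methoxyphenyl)propanoic acid | O=C(O)C[C@@H](c1ccc(OC)cc1)c1c(OC)cc(OC)c(C(=O)CCc2ccccc2)c1F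
F2 | step 6 | (3S)-3-[2-hydroxy-4,6-dimethoxy-3-(3-phenylpropanoyl)phenyl]-3-(4-methoxyphenyl)propanoic acid | O=C(O)C[C@@H](c1ccc(OC)cc1)c1c(OC)cc(OC)c(C(=O)CCc2ccccc2)c1O
F3 | step 4 | racemic 1-{3-[2-(1,3,2-benzodioxaborol-2-yl)-1-(4-methoxyphenyl)ethyl]-2-fluoro-4,6-dimethoxyphenyl}-3-phenylpropan-1-one | O=C(CCc1ccccc1)c1c(OC)cc(OC)c(C(CB2Oc3ccccc3O2)c2ccc(OC)cc2)c1F
F4 | step 4 | racemic 1-{2-fluoro-3-[2-hydroxy-1-(4-methoxyphenyl)ethyl]-4,6-dimethoxyphenyl}-3-phenylpropan-1-one | OCC(c1ccc(OC)cc1)c1c(OC)cc(OC)c(C(=O)CCc2ccccc2)c1F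
F5 | step 4 | (2S)-2-[2-fluoro-4,6-dimethoxy-3-(3-phenylpropanoyl)phenyl]-2-(4-methoxyphenyl)ethyl (2S)-2-methoxy-2-phenylacetate | CO[C@H](C(=O)OC[C@@H](c1ccc(OC)cc1)c1c(OC)cc(OC)c(C(=O)CCc2ccccc2)c1F)c1ccccc1
F6 | step 4 | (2R)-2-[2-fluoro-4,6-dimethoxy-3-(3-phenylpropanoyl)phenyl]-2-(4-methoxyphenyl)ethyl (2S)-2-methoxy-2-phenylacetate | CO[C@H](C(=O)OC[C@H](c1ccc(OC)cc1)c1c(OC)cc(OC)c(C(=O)CCc2ccccc2)c1F)c1ccccc1
F7 | step 2 | (2-fluoro-4,6-dimethoxyphenyl)lithium | [Li]c1c(F)cc(OC)cc1OC
F8 | step 2 | 2-bromo-1-fluoro-3,5-dimethoxybenzene | COc1cc(F)c(Br)c(OC)c1
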